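**Retrosynthetic overview**
- Target ⇐ global O‑debenzylation; the open 1,3‑diol arm ⇐ tethered syn‑hydrosilylation of a cis‑diaryl trisubstituted alkene, then C–Si → C–O oxidation with retention.
- That alkene ⇐ Suzuki coupling on ring B of a trans‑α,β‑dibenzyl‑γ‑butyrolactone ⇐ enolate alkylation of an (R)‑β‑benzyl lactone with a phenylcoumaran benzylic bromide.
- Phenylcoumaran ⇐ acid‑mediated C7–O(aryl) ring closure of an anti diol ⇐ hydroboration–oxidation (C–B → C–O) of a cis‑diaryl alkene from 5‑iodovanillin.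
- (R)‑β‑Benzyl lactone ⇐ Stobbe condensation, asymmetric hydrogenation, reduction and lactonisation from 5‑bromovanillin.
- Both alkenes ⇐ one (Z)‑α‑bromoacrylate‑derived alkenylboronate from O‑benzylvanillin. Ring order: dihydrobenzofuran first (step 7), lactone second (step 12).

Locants used below: in each C6–C3 arm, C7 carries the 4‑oxy‑3‑methoxyphenyl ring, C8 carries ring A or ring B, C9 is the CH2O carbon. Ring A is the benzofuran arene; ring B is the arene of the open diol arm.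

Assumption: the sense of induction of IpcBH2 and [Rh(cod)((S,S)-Et-DuPhos)]BF4 is assigned by analogy with simple model substrates; the antipodal reagent or ligand would be used if a first run shows the opposite sense. For [Rh(cod)(chiraphos)]BF4 the sense is to be established on the first run.

Step 1
Reactants: 1 4-(benzyloxy)-3-methoxybenzaldehyde; 2 ethyl (triphenylphosphoranylidene)acetate
Product: 4 ethyl (2Z)-3-[4-(benzyloxy)-3-methoxyphenyl]-2-bromoprop-2-enoate, via bromo ylide 3 (not isolated)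
Conditions: 2, NBS, CH2Cl2, −20 °C; then 1, −20 °C to rt
Reagents that add atoms: N-bromosuccinimide O=C1CCC(=O)N1Br
Why: One-pot bromination of the stabilised ylide and Wittig olefination give the Z α-bromoacrylate (bromine cis to the aryl group), the geometry that later places the two aryl groups cis.

Step 2
Reactants: 4 ethyl (2Z)-3-[4-(benzyloxy)-3-methoxyphenyl]-2-bromoprop-2-enoate
Product: 5 (2Z)-3-[4-(benzyloxy)-3-methoxyphenyl]-2-bromoprop-2-en-1-ol
Conditions: i-Bu2AlH (2.3 equiv), CH2Cl2, −78 °C; Rochelle salt work-up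
Reagents that add atoms: none
Why: 1,2-Reduction of the conjugated ester with i-Bu2AlH at low temperature gives the allylic alcohol without touching the alkenyl bromide or the alkene geometry.

Step 3
Reactants: 5 (2Z)-3-[4-(benzyloxy)-3-methoxyphenyl]-2-bromoprop-2-en-1-ol
Product: 6 (2E)-3-[4-(benzyloxy)-3-methoxyphenyl]-2-(4,4,5,5-tetramethyl-1,3,2-dioxaborolan-2-yl)prop-2-en-1-ol
Conditions: B2pin2, PdCl2(PPh3)2 (3 mol%), PPh3, KOPh, toluene, 50 °C
Reagents that add atoms: bis(pinacolato)diboron CC1(C)OB(OC1(C)C)B1OC(C)(C)C(C)(C)O1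
Why: Miyaura borylation of the alkenyl bromide proceeds with retention of geometry, so boron ends cis to the aryl group.

Step 4
Reactants: 6 (2E)-3-[4-(benzyloxy)-3-methoxyphenyl]-2-(4,4,5,5-tetramethyl-1,3,2-dioxaborolan-2-yl)prop-2-en-1-ol
Product: 7 tert-butyl{[(2E)-3-[4-(benzyloxy)-3-methoxyphenyl]-2-(4,4,5,5-tetramethyl-1,3,2-dioxaborolan-2-yl)prop-2-en-1-yl]oxy}dimethylsilane
Conditions: TBSCl, imidazole, DMF, rt
Reagents that add atoms: tert-butyldimethylsilyl chloride CC(C)(C)[Si](C)(C)Cl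
Why: Standard silylation masks the primary hydroxyl of the ring A arm, which must stay protected through bromination and the enolate alkylation of step 13.

Step 5
Reactants: 7 tert-butyl{[(2E)-3-[4-(benzyloxy)-3-methoxyphenyl]-2-(4,4,5,5-tetramethyl-1,3,2-dioxaborolan-2-yl)prop-2-en-1-yl]oxy}dimethylsilane; 8 4-hydroxy-3-iodo-5-methoxybenzaldehyde (5-iodovanillin)
Product: 9 3-[(1E)-1-[4-(benzyloxy)-3-methoxyphenyl]-3-[(tert-butyldimethylsilyl)oxy]prop-1-en-2-yl]-4-hydroxy-5-methoxybenzaldehyde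
Conditions: Pd(OAc)2 (3 mol%), SPhos (6 mol%), K3PO4, THF/H2O (10:1), 45 °C
Reagents that add atoms: none
Why: Suzuki–Miyaura coupling of the aryl iodide with the alkenylboronate is stereoretentive and gives the trisubstituted alkene with the two aryl groups cis, the free phenol and aldehyde being tolerated.

Step 6
Reactants: 9 3-[(1E)-1-[4-(benzyloxy)-3-methoxyphenyl]-3-[(tert-butyldimethylsilyl)oxy]prop-1-en-2-yl]-4-hydroxy-5-methoxybenzaldehyde
Product: 11 (1R,2R)-1-[4-(benzyloxy)-3-methoxyphenyl]-3-[(tert-butyldimethylsilyl)oxy]-2-[2-hydroxy-5-(hydroxymethyl)-3-methoxyphenyl]propan-1-ol, via tris-boryl adduct 10 (not isolated)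
Conditions: IpcBH2 (4 equiv, from (+)-α-pinene, freed from (IpcBH2)2·TMEDA with BF3·OEt2), THF, −25 °C, 36 h; then 3 M NaOH, 30% H2O2, 0 °C
Reagents that add atoms: hydrogen peroxide OO
Why: Brown asymmetric hydroboration–oxidation adds boron to the less substituted C7 and hydrogen to C8 on one face (syn addition), the C–B to C–O oxidation retains configuration so the cis-diaryl alkene gives the anti 1R,2R array, and the excess borane reduces the aldehyde to the benzylic alcohol needed later.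

Step 7
Reactants: 11 (1R,2R)-1-[4-(benzyloxy)-3-methoxyphenyl]-3-[(tert-butyldimethylsilyl)oxy]-2-[2-hydroxy-5-(hydroxymethyl)-3-methoxyphenyl]propan-1-ol
Product: 12 [(2S,3R)-2-[4-(benzyloxy)-3-methoxyphenyl]-3-{[(tert-butyldimethylsilyl)oxy]methyl}-7-methoxy-2,3-dihydro-1-benzofuran-5-yl]methanol
Conditions: CSA (5 mol%), CH2Cl2 (0.01 M), 0 °C
Reagents that add atoms: none
Why: Acid-mediated intramolecular etherification at the p-alkoxybenzylic C7 (the invertive and the cationic pathway converge) forms the C7–O(aryl) bond and the trans 2S,3R dihydrobenzofuran under control of the fixed C8 centre.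

Step 8
Reactants: 12 [(2S,3R)-2-[4-(benzyloxy)-3-methoxyphenyl]-3-{[(tert-butyldimethylsilyl)oxy]methyl}-7-methoxy-2,3-dihydro-1-benzofuran-5-yl]methanol
Product: 13 {[(2S,3R)-2-[4-(benzyloxy)-3-methoxyphenyl]-5-(bromomethyl)-7-methoxy-2,3-dihydro-1-benzofuran-3-yl]methoxy}(tert-butyl)dimethylsilane
Conditions: CBr4, PPh3, CH2Cl2, 0 °C; used at once
Reagents that add atoms: tetrabromomethane BrC(Br)(Br)Br
Why: Appel bromination converts the only free (benzylic) hydroxyl into the bromide under neutral conditions that spare the silyl ether and the cyclic benzylic aryl ether.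

Step 9
Reactants: 14 3-bromo-4-hydroxy-5-methoxybenzaldehyde (5-bromovanillin)
Product: 15 4-(benzyloxy)-3-bromo-5-methoxybenzaldehyde
Conditions: BnBr, K2CO3, DMF, rt
Reagents that add atoms: benzyl bromide BrCc1ccccc1
Why: Williamson etherification of the acidic phenol protects ring B for the Stobbe, enolate and cross-coupling steps.

Step 10
Reactants: 15 4-(benzyloxy)-3-bromo-5-methoxybenzaldehyde; 16 dimethyl succinate
Product: 17 (3E)-4-[4-(benzyloxy)-3-bromo-5-methoxyphenyl]-3-(methoxycarbonyl)but-3-enoic acid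
Conditions: NaOMe, MeOH, reflux; then 2 M HCl
Reagents that add atoms: none
Why: Stobbe condensation of the aldehyde with the succinate gives the E arylidene succinic half-ester.

Step 11
Reactants: 17 (3E)-4-[4-(benzyloxy)-3-bromo-5-methoxyphenyl]-3-(methoxycarbonyl)but-3-enoic acid
Product: 18 (3R)-4-[4-(benzyloxy)-3-bromo-5-methoxyphenyl]-3-(methoxycarbonyl)butanoic acid
Conditions: [Rh(cod)((S,S)-Et-DuPhos)]BF4 (0.5 mol%), H2 (5 bar), NaOMe (0.1 equiv), MeOH, rt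
Reagents that add atoms: none
Why: Asymmetric hydrogenation of the carboxylate-chelating itaconate half-ester with [Rh(cod)((S,S)-Et-DuPhos)]BF4 sets the R stereocentre, the aryl bromide and benzyl ether being inert.

Step 12
Reactants: 18 (3R)-4-[4-(benzyloxy)-3-bromo-5-methoxyphenyl]-3-(methoxycarbonyl)butanoic acid
Product: 20 (4R)-4-[4-(benzyloxy)-3-bromo-5-methoxybenzyl]oxolan-2-one, via hydroxy acid 19 (not isolated)
Conditions: KOH (1.0 equiv), MeOH, evaporate; LiBH4, THF, 0 °C to rt; then 2 M HCl, rt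
Reagents that add atoms: none
Why: Chemoselective LiBH4 reduction of the methyl ester beside the carboxylate, then acid lactonisation, forms the γ-butyrolactone without touching the stereocentre.

Step 13
Reactants: 20 (4R)-4-[4-(benzyloxy)-3-bromo-5-methoxybenzyl]oxolan-2-one; 13 {[(2S,3R)-2-[4-(benzyloxy)-3-methoxyphenyl]-5-(bromomethyl)-7-methoxy-2,3-dihydro-1-benzofuran-3-yl]methoxy}(tert-butyl)dimethylsilane
Product: 22 (3R,4R)-4-[4-(benzyloxy)-3-bromo-5-methoxybenzyl]-3-{[(2S,3R)-2-[4-(benzyloxy)-3-methoxyphenyl]-3-{[(tert-butyldimethylsilyl)oxy]methyl}-7-methoxy-2,3-dihydro-1-benzofuran-5-yl]methyl}oxolan-2-one, via lithium enolate 21 (not isolated)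
Conditions: LiN(SiMe3)2 (1.1 equiv), THF, −78 °C; DMPU; 13, −78 to −30 °C
Reagents that add atoms: none
Why: Alkylation of the lactone lithium enolate occurs anti to the β-benzyl group and gives the trans 3R,4R dibenzylbutyrolactone.

Step 14
Reactants: 22 (3R,4R)-4-[4-(benzyloxy)-3-bromo-5-methoxybenzyl]-3-{[(2S,3R)-2-[4-(benzyloxy)-3-methoxyphenyl]-3-{[(tert-butyldimethylsilyl)oxy]methyl}-7-methoxy-2,3-dihydro-1-benzofuran-5-yl]methyl}oxolan-2-one; 6 (2E)-3-[4-(benzyloxy)-3-methoxyphenyl]-2-(4,4,5,5-tetramethyl-1,3,2-dioxaborolan-2-yl)prop-2-en-1-ol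
Product: 23 (3R,4R)-4-{4-(benzyloxy)-3-[(1E)-1-[4-(benzyloxy)-3-methoxyphenyl]-3-hydroxyprop-1-en-2-yl]-5-methoxybenzyl}-3-{[(2S,3R)-2-[4-(benzyloxy)-3-methoxyphenyl]-3-{[(tert-butyldimethylsilyl)oxy]methyl}-7-methoxy-2,3-dihydro-1-benzofuran-5-yl]methyl}oxolan-2-one
Conditions: Pd(OAc)2 (5 mol%), SPhos (10 mol%), K3PO4, dioxane/H2O (10:1), 70 °C
Reagents that add atoms: none
Why: Suzuki–Miyaura coupling of the ring B aryl bromide with the alkenylboronate is stereoretentive and installs the cis-diaryl trisubstituted allylic alcohol.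

Step 15
Reactants: 23 (3R,4R)-4-{4-(benzyloxy)-3-[(1E)-1-[4-(benzyloxy)-3-methoxyphenyl]-3-hydroxyprop-1-en-2-yl]-5-methoxybenzyl}-3-{[(2S,3R)-2-[4-(benzyloxy)-3-methoxyphenyl]-3-{[(tert-butyldimethylsilyl)oxy]methyl}-7-methoxy-2,3-dihydro-1-benzofuran-5-yl]methyl}oxolan-2-one
Product: 26 (3R,4R)-4-{4-(benzyloxy)-3-[(1S,2S)-1-[4-(benzyloxy)-3-methoxyphenyl]-1,3-dihydroxypropan-2-yl]-5-methoxybenzyl}-3-{[(2S,3R)-2-[4-(benzyloxy)-3-methoxyphenyl]-3-(hydroxymethyl)-7-methoxy-2,3-dihydro-1-benzofuran-5-yl]methyl}oxolan-2-one, via hydridosilyl ether 24 (not isolated), via oxasilolane 25 (not isolated)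
Conditions: Ph2SiHCl, Et3N, CH2Cl2, 0 °C; [Rh(cod)(chiraphos)]BF4 (4 mol%, ligand of the enantiomeric series that gives the 1S,2S diol), acetone, 40 °C; Bu4NF, KHCO3, 30% H2O2, THF/MeOH, 0 °C to rt
Reagents that add atoms: hydrogen peroxide OO
Why: Proposed new method: silylation of the allylic hydroxyl gives a Si–H tether, the cationic chiral rhodium diphosphine catalyst then effects a 5-endo syn-hydrosilylation that is forced by the tether to put silicon on C7 and hydrogen on C8 from one alkene face, and Tamao–Fleming oxidation replaces C7–Si by C7–O with retention so that the cis-diaryl alkene gives the anti 1S,2S diol while fluoride also removes the TBS group; the closest known reaction type is the rhodium–diphosphine-catalysed enantioselective intramolecular hydrosilylation of cinnamyl-type silyl ethers followed by Tamao oxidation to 1,3-diols, here extended to a trisubstituted 2,3-diaryl alkene that creates two adjacent stereocentres.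

Step 16
Reactants: 26 (3R,4R)-4-{4-(benzyloxy)-3-[(1S,2S)-1-[4-(benzyloxy)-3-methoxyphenyl]-1,3-dihydroxypropan-2-yl]-5-methoxybenzyl}-3-{[(2S,3R)-2-[4-(benzyloxy)-3-methoxyphenyl]-3-(hydroxymethyl)-7-methoxy-2,3-dihydro-1-benzofuran-5-yl]methyl}oxolan-2-one
Product: 27 (3R,4R)-4-{3-[(1S,2S)-1,3-dihydroxy-1-(4-hydroxy-3-methoxyphenyl)propan-2-yl]-4-hydroxy-5-methoxybenzyl}-3-{[(2S,3R)-2-(4-hydroxy-3-methoxyphenyl)-3-(hydroxymethyl)-7-methoxy-2,3-dihydro-1-benzofuran-5-yl]methyl}oxolan-2-one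
Conditions: H2 (1 atm), 10% Pd/C, EtOAc/EtOH, rt, stopped at full conversion
Reagents that add atoms: none
Why: Hydrogenolysis of the three aryl benzyl ethers over Pd/C under neutral conditions is much faster than cleavage of the benzylic alcohol or of the cyclic benzylic aryl ether and releases the target.

**Compound list**
1 | 4-(benzyloxy)-3-methoxybenzaldehyde | O=Cc1ccc(OCc2ccccc2)c(OC)c1 | starting material
2 | ethyl (triphenylphosphoranylidene)acetate | CCOC(=O)C=P(c1ccccc1)(c1ccccc1)c1ccccc1 | starting material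
3 | ethyl bromo(triphenylphosphoranylidene)acetate | CCOC(=O)C(Br)=P(c1ccccc1)(c1ccccc1)c1ccccc1 | intermediate
4 | ethyl (2Z)-3-[4-(benzyloxy)-3-methoxyphenyl]-2-bromoprop-2-enoate | CCOC(=O)/C(Br)=C/c1ccc(OCc2ccccc2)c(OC)c1 | intermediate
5 | (2Z)-3-[4-(benzyloxy)-3-methoxyphenyl]-2-bromoprop-2-en-1-ol | OC/C(Br)=C/c1ccc(OCc2ccccc2)c(OC)c1 | intermediate
6 | (2E)-3-[4-(benzyloxy)-3-methoxyphenyl]-2-(4,4,5,5-tetramethyl-1,3,2-dioxaborolan-2-yl)prop-2-en-1-ol (boron cis to aryl) | OC/C(B1OC(C)(C)C(C)(C)O1)=C/c1ccc(OCc2ccccc2)c(OC)c1 | intermediate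
7 | tert-butyl{[(2E)-3-[4-(benzyloxy)-3-methoxyphenyl]-2-(4,4,5,5-tetramethyl-1,3,2-dioxaborolan-2-yl)prop-2-en-1-yl]oxy}dimethylsilane | CC(C)(C)[Si](C)(C)OC/C(B1OC(C)(C)C(C)(C)O1)=C/c1ccc(OCc2ccccc2)c(OC)c1 | intermediate
8 | 4-hydroxy-3-iodo-5-methoxybenzaldehyde (5-iodovanillin) | COc1cc(C=O)cc(I)c1O | starting material
9 | 3-[(1E)-1-[4-(benzyloxy)-3-methoxyphenyl]-3-[(tert-butyldimethylsilyl)oxy]prop-1-en-2-yl]-4-hydroxy-5-methoxybenzaldehyde (aryl groups cis) | CC(C)(C)[Si](C)(C)OC/C(c1cc(C=O)cc(OC)c1O)=C/c1ccc(OCc2ccccc2)c(OC)c1 | intermediate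
10 | tris(isopinocampheylboryl) adduct of 9: C7–BH(Ipc), phenol O–BH(Ipc), benzylic CH2O–BH(Ipc), 1R,2R | COc1cc([C@H]([BH][C@@H]3C[C@@H]4C[C@H]([C@H]3C)C4(C)C)[C@@H](CO[Si](C)(C)C(C)(C)C)c2cc(CO[BH][C@@H]3C[C@@H]4C[C@H]([C@H]3C)C4(C)C)cc(OC)c2O[BH][C@@H]3C[C@@H]4C[C@H]([C@H]3C)C4(C)C)ccc1OCc1ccccc1 | intermediate
11 | (1R,2R)-1-[4-(benzyloxy)-3-methoxyphenyl]-3-[(tert-butyldimethylsilyl)oxy]-2-[2-hydroxy-5-(hydroxymethyl)-3-methoxyphenyl]propan-1-ol | COc1cc([C@H](O)[C@@H](CO[Si](C)(C)C(C)(C)C)c2cc(CO)cc(OC)c2O)ccc1OCc1ccccc1 | intermediate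
12 | [(2S,3R)-2-[4-(benzyloxy)-3-methoxyphenyl]-3-{[(tert-butyldimethylsilyl)oxy]methyl}-7-methoxy-2,3-dihydro-1-benzofuran-5-yl]methanol | OCc1cc(OC)c2c(c1)[C@H](CO[Si](C)(C)C(C)(C)C)[C@@H](c1ccc(OCc3ccccc3)c(OC)c1)O2 | intermediate
13 | {[(2S,3R)-2-[4-(benzyloxy)-3-methoxyphenyl]-5-(bromomethyl)-7-methoxy-2,3-dihydro-1-benzofuran-3-yl]methoxy}(tert-butyl)dimethylsilane | BrCc1cc(OC)c2c(c1)[C@H](CO[Si](C)(C)C(C)(C)C)[C@@H](c1ccc(OCc3ccccc3)c(OC)c1)O2 | intermediate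
14 | 3-bromo-4-hydroxy-5-methoxybenzaldehyde (5-bromovanillin) | COc1cc(C=O)cc(Br)c1O | starting material
15 | 4-(benzyloxy)-3-bromo-5-methoxybenzaldehyde | COc1cc(C=O)cc(Br)c1OCc1ccccc1 | intermediate
16 | dimethyl succinate | COC(=O)CCC(=O)OC | starting material
17 | (3E)-4-[4-(benzyloxy)-3-bromo-5-methoxyphenyl]-3-(methoxycarbonyl)but-3-enoic acid | COC(=O)/C(CC(=O)O)=C/c1cc(Br)c(OCc2ccccc2)c(OC)c1 | intermediate
18 | (3R)-4-[4-(benzyloxy)-3-bromo-5-methoxyphenyl]-3-(methoxycarbonyl)butanoic acid | COC(=O)[C@@H](CC(=O)O)Cc1cc(Br)c(OCc2ccccc2)c(OC)c1 | intermediate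
19 | (3R)-4-[4-(benzyloxy)-3-bromo-5-methoxyphenyl]-3-(hydroxymethyl)butanoic acid | OC[C@@H](CC(=O)O)Cc1cc(Br)c(OCc2ccccc2)c(OC)c1 | intermediate
20 | (4R)-4-[4-(benzyloxy)-3-bromo-5-methoxybenzyl]oxolan-2-one | COc1cc(C[C@H]2COC(=O)C2)cc(Br)c1OCc1ccccc1 | intermediate
21 | lithium (4R)-4-[4-(benzyloxy)-3-bromo-5-methoxybenzyl]-4,5-dihydrofuran-2-olate | [Li+].COc1cc(C[C@H]2COC([O-])=C2)cc(Br)c1OCc1ccccc1 | intermediate
22 | (3R,4R)-4-[4-(benzyloxy)-3-bromo-5-methoxybenzyl]-3-{[(2S,3R)-2-[4-(benzyloxy)-3-methoxyphenyl]-3-{[(tert-butyldimethylsilyl)oxy]methyl}-7-methoxy-2,3-dihydro-1-benzofuran-5-yl]methyl}oxolan-2-one | COc1cc(C[C@H]2COC(=O)[C@@H]2Cc2cc(OC)c3c(c2)[C@H](CO[Si](C)(C)C(C)(C)C)[C@@H](c2ccc(OCc4ccccc4)c(OC)c2)O3)cc(Br)c1OCc1ccccc1 | intermediate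
23 | (3R,4R)-4-{4-(benzyloxy)-3-[(1E)-1-[4-(benzyloxy)-3-methoxyphenyl]-3-hydroxyprop-1-en-2-yl]-5-methoxybenzyl}-3-{[(2S,3R)-2-[4-(benzyloxy)-3-methoxyphenyl]-3-{[(tert-butyldimethylsilyl)oxy]methyl}-7-methoxy-2,3-dihydro-1-benzofuran-5-yl]methyl}oxolan-2-one (aryl groups cis) | COc1cc(/C=C(/CO)c2cc(C[C@H]3COC(=O)[C@@H]3Cc3cc(OC)c4c(c3)[C@H](CO[Si](C)(C)C(C)(C)C)[C@@H](c3ccc(OCc5ccccc5)c(OC)c3)O4)cc(OC)c2OCc2ccccc2)ccc1OCc1ccccc1 | intermediate
24 | diphenylsilyl (Si–H) ether of the allylic hydroxyl of 23 | COc1cc(/C=C(/CO[SiH](c6ccccc6)c6ccccc6)c2cc(C[C@H]3COC(=O)[C@@H]3Cc3cc(OC)c4c(c3)[C@H](CO[Si](C)(C)C(C)(C)C)[C@@H](c3ccc(OCc5ccccc5)c(OC)c3)O4)cc(OC)c2OCc2ccccc2)ccc1OCc1ccccc1 | intermediate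
25 | (3S,4S)-3-[4-(benzyloxy)-3-methoxyphenyl]-2,2-diphenyl-1,2-oxasilolan-4-yl derivative: ring B of 22 carries this oxasilolane at C4 in place of bromine | COc1cc([C@H]6[Si](c7ccccc7)(c7ccccc7)OC[C@@H]6c2cc(C[C@H]3COC(=O)[C@@H]3Cc3cc(OC)c4c(c3)[C@H](CO[Si](C)(C)C(C)(C)C)[C@@H](c3ccc(OCc5ccccc5)c(OC)c3)O4)cc(OC)c2OCc2ccccc2)ccc1OCc1ccccc1 | intermediate
26 | (3R,4R)-4-{4-(benzyloxy)-3-[(1S,2S)-1-[4-(benzyloxy)-3-methoxyphenyl]-1,3-dihydroxypropan-2-yl]-5-methoxybenzyl}-3-{[(2S,3R)-2-[4-(benzyloxy)-3-methoxyphenyl]-3-(hydroxymethyl)-7-methoxy-2,3-dihydro-1-benzofuran-5-yl]methyl}oxolan-2-one | COc1cc([C@@H](O)[C@H](CO)c2cc(C[C@H]3COC(=O)[C@@H]3Cc3cc(OC)c4c(c3)[C@H](CO)[C@@H](c3ccc(OCc5ccccc5)c(OC)c3)O4)cc(OC)c2OCc2ccccc2)ccc1OCc1ccccc1 | intermediate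
27 | (3R,4R)-4-{3-[(1S,2S)-1,3-dihydroxy-1-(4-hydroxy-3-methoxyphenyl)propan-2-yl]-4-hydroxy-5-methoxybenzyl}-3-{[(2S,3R)-2-(4-hydroxy-3-methoxyphenyl)-3-(hydroxymethyl)-7-methoxy-2,3-dihydro-1-benzofuran-5-yl]methyl}oxolan-2-one (CNP0199264.2) | COc1cc([C@@H](O)[C@H](CO)c2cc(C[C@H]3COC(=O)[C@@H]3Cc3cc(OC)c4c(c3)[C@H](CO)[C@@H](c3ccc(O)c(OC)c3)O4)cc(OC)c2O)ccc1O | target

**Totals**
Total step count: 16. Longest linear sequence: 12 steps (steps 1–8, then 13–16).

**Three steps most likely to fail**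

Step 15 (the proposed new step). The hindered trisubstituted alkene may hydrosilylate slowly or with poor face selectivity. The fallback is known chemistry; it sets out from 23 and comes back at 26. Brown hydroboration of 23 with IpcBH2 made from (−)-α-pinene (THF, −25 °C) gives the bis(isopinocampheylboryl) adduct F4. Oxidation with NaOH/H2O2 gives the TBS-protected 1S,2S diol F5, and Bu4NF in THF removes the silyl group to give 26.

Step 6. With a free phenol and an aldehyde present, the regio- and face selectivity of the borane are uncertain. The fallback sets out from 9 and comes back at 12. Asymmetric hydrogenation of 9 with [Ir(cod)(tBu-PHOX)]BArF of the handedness that delivers the drawn configuration (H2, 50 bar, CH2Cl2) sets C8 and gives the 2R diarylpropane aldehyde F1. DDQ in CH2Cl2 then abstracts hydride from the p-alkoxybenzylic C7 and the ring A phenol traps the cation, giving the trans dihydrobenzofuran aldehyde F2. NaBH4 in MeOH reduces F2 to 12.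

Step 14. The α-substituted alkenylboronate may protodeboronate before it couples with the electron-rich, ortho-substituted aryl bromide. The fallback reverses the polarity; it sets out from 22 and comes back at 23. Miyaura borylation of 22 (B2pin2, PdCl2(dppf), KOAc, dioxane, 90 °C) gives the ring B pinacol boronate F3, which is coupled with alkenyl bromide 5 (Pd(OAc)2, SPhos, K3PO4, dioxane/H2O) to give 23 with retention of geometry.

**Further compounds**
F1 | step 6 | 3-[(2R)-1-[4-(benzyloxy)-3-methoxyphenyl]-3-[(tert-butyldimethylsilyl)oxy]propan-2-yl]-4-hydroxy-5-methoxybenzaldehyde | CC(C)(C)[Si](C)(C)OC[C@H](Cc1ccc(OCc2ccccc2)c(OC)c1)c1cc(C=O)cc(OC)c1O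
F2 | step 6 | (2S,3R)-2-[4-(benzyloxy)-3-methoxyphenyl]-3-{[(tert-butyldimethylsilyl)oxy]methyl}-7-methoxy-2,3-dihydro-1-benzofuran-5-carbaldehyde | O=Cc1cc(OC)c2c(c1)[C@H](CO[Si](C)(C)C(C)(C)C)[C@@H](c1ccc(OCc3ccccc3)c(OC)c1)O2
F3 | step 14 | pinacol boronate of 22 (bromine replaced by 4,4,5,5-tetramethyl-1,3,2-dioxaborolan-2-yl) | COc1cc(C[C@H]2COC(=O)[C@@H]2Cc2cc(OC)c3c(c2)[C@H](CO[Si](C)(C)C(C)(C)C)[C@@H](c2ccc(OCc4ccccc4)c(OC)c2)O3)cc(B2OC(C)(C)C(C)(C)O2)c1OCc1ccccc1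
F4 | step 15 | bis(isopinocampheylboryl) adduct of 23: C7–BH(Ipc) and C9–O–BH(Ipc) on the ring B arm, 1S,2S | COc1cc([C@@H]([BH][C@H]6C[C@H]7C[C@@H]([C@@H]6C)C7(C)C)[C@H](CO[BH][C@H]6C[C@H]7C[C@@H]([C@@H]6C)C7(C)C)c2cc(C[C@H]3COC(=O)[C@@H]3Cc3cc(OC)c4c(c3)[C@H](CO[Si](C)(C)C(C)(C)C)[C@@H](c3ccc(OCc5ccccc5)c(OC)c3)O4)cc(OC)c2OCc2ccccc2)ccc1OCc1ccccc1
F5 | step 15 | 26 with the hydroxymethyl group of the dihydrobenzofuran still protected as its TBS ether | COc1cc([C@@H](O)[C@H](CO)c2cc(C[C@H]3COC(=O)[C@@H]3Cc3cc(OC)c4c(c3)[C@H](CO[Si](C)(C)C(C)(C)C)[C@@H](c3ccc(OCc5ccccc5)c(OC)c3)O4)cc(OC)c2OCc2ccccc2)ccc1OCc1ccccc1
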